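**Retrosynthetic overview**
1. The target, (S)-7-hydroxy-8-methoxy-3-(2,3,4,5-tetramethoxyphenyl)chroman, is traced back to the C8 phenol 18 by O-methylation at C8 and removal of a MOM ether at C7.
2. Feature used: ring A carries three oxygens in a row (C7–O, C8–O, C8a–O1), and the C8a–O1 and C8–O bonds sit on adjacent ring carbons. Both are cut at once to a C8–C8a aryne, so ring C (the pyran) and the C8 hydroxyl arise together from the open-chain (S)-bromo alcohol 14.
3. 14 comes from auxiliary-controlled benzylation of the ring B arylacetyl imide 7 with the ring A benzylic bromide 11 (sets C3), then reductive removal of the auxiliary.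
4. 7 comes from 1,2,3,4-tetramethoxybenzene (ortho-lithiation/ethylene oxide, oxidation, N-acylation); 11 comes from 2-bromo-4-hydroxybenzaldehyde (MOM ether, reduction, Appel).
5. Ring order: rings A and B are purchased; ring C is the only ring made, in step 9.

Key step: step 9

Assumption: the sense of induction in step 7 is that of the chelated Z-enolate model (electrophile enters anti to the C4 benzyl group). On that model (S)-4-benzyl-2-oxazolidinone gives the (S) centre, and the descriptor is unchanged on reduction because CH2OH, like the imide carbonyl, outranks the aryl group.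

**Route**

Step 1
Reactants: 1 1,2,3,4-tetramethoxybenzene
Product: 3 2-(2,3,4,5-tetramethoxyphenyl)ethanol, via aryllithium 2 (not isolated)
Conditions: n-BuLi, TMEDA, THF, 0 °C; ethylene oxide (THF solution), −78 °C → rt; aq NH4Cl
Reagents that add atoms: ethylene oxide, C1CO1
Why: Directed ortho-lithiation at one of the two equivalent free ring positions next to an OMe group, followed by epoxide ring-opening by the aryllithium, should give the 2-arylethanol.

Step 2
Reactants: 3 2-(2,3,4,5-tetramethoxyphenyl)ethanol
Product: 4 2-(2,3,4,5-tetramethoxyphenyl)acetic acid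
Conditions: TEMPO (cat.), PhI(OAc)2 (2.2 equiv), MeCN/H2O, rt
Reagents that add atoms: water, O
Why: Oxoammonium (TEMPO/PhI(OAc)2) oxidation of a primary alcohol in aqueous MeCN runs through the aldehyde hydrate to the acid and avoids chlorine-based oxidants that could halogenate the electron-rich ring.

Step 3
Reactants: 4 2-(2,3,4,5-tetramethoxyphenyl)acetic acid; 5 (S)-4-benzyl-2-oxazolidinone
Product: 7 (S)-4-benzyl-3-[2-(2,3,4,5-tetramethoxyphenyl)acetyl]oxazolidin-2-one, via mixed pivalic anhydride 6 (not isolated)
Conditions: t-BuCOCl, Et3N, THF, −20 °C; then LiCl, 5, −20 °C → rt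
Reagents that add atoms: none
Why: N-Acylation of the oxazolidinone through the mixed pivalic anhydride (LiCl/Et3N variant) should occur at the less hindered arylacetyl carbonyl.

Step 4
Reactants: 8 2-bromo-4-hydroxybenzaldehyde
Product: 9 2-bromo-4-(methoxymethoxy)benzaldehyde
Conditions: MOMCl, i-Pr2NEt, CH2Cl2, 0 °C → rt
Reagents that add atoms: chloromethyl methyl ether (MOMCl), COCCl
Why: O-Alkylation of the phenol (MOM protection) under amine base is routine and leaves the aldehyde and aryl bromide untouched.

Step 5
Reactants: 9 2-bromo-4-(methoxymethoxy)benzaldehyde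
Product: 10 [2-bromo-4-(methoxymethoxy)phenyl]methanol
Conditions: NaBH4, MeOH, 0 °C
Reagents that add atoms: none
Why: Borohydride reduction of the aldehyde to the benzylic alcohol is chemoselective over the aryl bromide and the MOM acetal.

Step 6
Reactants: 10 [2-bromo-4-(methoxymethoxy)phenyl]methanol
Product: 11 2-bromo-1-(bromomethyl)-4-(methoxymethoxy)benzene
Conditions: CBr4, PPh3, CH2Cl2, 0 °C; used at once
Reagents that add atoms: carbon tetrabromide, BrC(Br)(Br)Br
Why: The Appel reaction converts the benzylic alcohol to the bromide under essentially neutral conditions that spare the acid-labile MOM group.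

Step 7
Reactants: 7 (S)-4-benzyl-3-[2-(2,3,4,5-tetramethoxyphenyl)acetyl]oxazolidin-2-one; 11 2-bromo-1-(bromomethyl)-4-(methoxymethoxy)benzene
Product: 13 (S)-4-benzyl-3-[(S)-3-(2-bromo-4-(methoxymethoxy)phenyl)-2-(2,3,4,5-tetramethoxyphenyl)propanoyl]oxazolidin-2-one, via sodium Z-enolate 12 (not isolated)
Conditions: NaHMDS, THF, −78 °C; then 11, −78 → −40 °C; AcOH quench at −78 °C
Reagents that add atoms: none
Why: Evans asymmetric alkylation, in which the chelated sodium Z-enolate is benzylated on the face opposite the C4 benzyl group of the auxiliary, should set the (S) configuration of the future C3, and the cold acidic quench guards the acidic α-aryl centre against epimerisation.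

Step 8
Reactants: 13 (S)-4-benzyl-3-[(S)-3-(2-bromo-4-(methoxymethoxy)phenyl)-2-(2,3,4,5-tetramethoxyphenyl)propanoyl]oxazolidin-2-one
Product: 14 (S)-3-[2-bromo-4-(methoxymethoxy)phenyl]-2-(2,3,4,5-tetramethoxyphenyl)propan-1-ol
Conditions: LiBH4, H2O (1 equiv), Et2O/THF, 0 °C
Reagents that add atoms: none
Why: Reductive cleavage of the N-acyl oxazolidinone by LiBH4 attacks the exocyclic carbonyl under non-enolising conditions, so the stereocentre, the aryl bromide and the MOM ether should survive and the auxiliary is recovered.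

Step 9
Reactants: 14 (S)-3-[2-bromo-4-(methoxymethoxy)phenyl]-2-(2,3,4,5-tetramethoxyphenyl)propan-1-ol
Product: 18 (S)-7-(methoxymethoxy)-3-(2,3,4,5-tetramethoxyphenyl)chroman-8-ol, via aryne alkoxide 15 (not isolated), via 8-lithiochroman 16 (not isolated), via lithium trimethoxyborate 17 (not isolated)
Conditions: LiTMP (4 equiv, from 2,2,6,6-tetramethylpiperidine and n-BuLi), THF, −78 → −20 °C; B(OMe)3 (6 equiv), −78 °C → rt; AcOH, 30% aq H2O2, 0 °C → rt
Reagents that add atoms: hydrogen peroxide, OO
Why: Proposed new method: LiTMP, which does not undergo Br–Li exchange, first forms the lithium alkoxide and then removes the ring A hydrogen between Br and the OMOM group, and on warming LiBr is lost to give aryne 15, whose tethered alkoxide adds to the aryne carbon that becomes C8a and leaves aryllithium 16 at C8, which B(OMe)3 captures as borate 17 and H2O2 oxidises by 1,2-aryl shift to the C8 phenol. The closest known reaction types are the base-induced aryne cyclisation of (2-haloaryl)propanols to chromans, the electrophilic quench of the aryllithium left by nucleophilic addition to an aryne, and aryllithium–borate–peroxide hydroxylation; only their union in one flask is untested. Ring C closes in a 6-exo-dig sense on the in-plane aryne π bond (O1–C8a), attack at C8 being out of reach of the three-atom tether. No stereocentre is formed, and the C3 methine is not acidic enough to be touched. The required regiochemistry (oxygen at C8a, lithium at C8) is secured both by the tether and by the inductive effect of the C7 OMOM oxygen, which favours the carbanion next to it; should 16 be protonated by the amine, the excess LiTMP relithiates the same C8 between O1 and OMOM before the borate is added.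

Step 10
Reactants: 18 (S)-7-(methoxymethoxy)-3-(2,3,4,5-tetramethoxyphenyl)chroman-8-ol
Product: 19 (S)-8-methoxy-7-(methoxymethoxy)-3-(2,3,4,5-tetramethoxyphenyl)chroman
Conditions: MeI, K2CO3, DMF, rt
Reagents that add atoms: iodomethane, CI
Why: Williamson O-methylation of the phenoxide should proceed cleanly, since no other acidic site is present.

Step 11
Reactants: 19 (S)-8-methoxy-7-(methoxymethoxy)-3-(2,3,4,5-tetramethoxyphenyl)chroman
Product: 20 (S)-8-methoxy-3-(2,3,4,5-tetramethoxyphenyl)chroman-7-ol (target)
Conditions: 2 M HCl (cat.), MeOH, 45 °C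
Reagents that add atoms: none
Why: Acid-catalysed acetal exchange removes the MOM group, while the aryl methyl ethers, the chroman ether and the non-acidic C3 centre are inert to dilute acid.

**Compound list**
1 | 1,2,3,4-tetramethoxybenzene | COc1ccc(OC)c(OC)c1OC | starting material
2 | (2,3,4,5-tetramethoxyphenyl)lithium | [Li]c1cc(OC)c(OC)c(OC)c1OC | intermediate
3 | 2-(2,3,4,5-tetramethoxyphenyl)ethanol | OCCc1cc(OC)c(OC)c(OC)c1OC | intermediate
4 | 2-(2,3,4,5-tetramethoxyphenyl)acetic acid | OC(=O)Cc1cc(OC)c(OC)c(OC)c1OC | intermediate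
5 | (S)-4-benzyl-2-oxazolidinone | O=C1N[C@@H](Cc2ccccc2)CO1 | starting material
6 | 2-(2,3,4,5-tetramethoxyphenyl)acetic pivalic anhydride | CC(C)(C)C(=O)OC(=O)Cc1cc(OC)c(OC)c(OC)c1OC | intermediate
7 | (S)-4-benzyl-3-[2-(2,3,4,5-tetramethoxyphenyl)acetyl]oxazolidin-2-one | O=C1OC[C@H](Cc2ccccc2)N1C(=O)Cc1cc(OC)c(OC)c(OC)c1OC | intermediate
8 | 2-bromo-4-hydroxybenzaldehyde | O=Cc1ccc(O)cc1Br | starting material
9 | 2-bromo-4-(methoxymethoxy)benzaldehyde | O=Cc1ccc(OCOC)cc1Br | intermediate
10 | [2-bromo-4-(methoxymethoxy)phenyl]methanol | OCc1ccc(OCOC)cc1Br | intermediate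
11 | 2-bromo-1-(bromomethyl)-4-(methoxymethoxy)benzene | BrCc1ccc(OCOC)cc1Br | intermediate
12 | sodium (Z)-enolate of imide 7 | [Na]O/C(=C\c1cc(OC)c(OC)c(OC)c1OC)N1C(=O)OC[C@@H]1Cc1ccccc1 | intermediate
13 | (S)-4-benzyl-3-[(S)-3-(2-bromo-4-(methoxymethoxy)phenyl)-2-(2,3,4,5-tetramethoxyphenyl)propanoyl]oxazolidin-2-one | O=C1OC[C@H](Cc2ccccc2)N1C(=O)[C@@H](Cc1ccc(OCOC)cc1Br)c1cc(OC)c(OC)c(OC)c1OC | intermediate
14 | (S)-3-[2-bromo-4-(methoxymethoxy)phenyl]-2-(2,3,4,5-tetramethoxyphenyl)propan-1-ol | COc1cc([C@H](Cc2ccc(OCOC)cc2Br)CO)c(OC)c(OC)c1OC | intermediate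
15 | lithium (S)-3-[4-(methoxymethoxy)-2,3-didehydrophenyl]-2-(2,3,4,5-tetramethoxyphenyl)propan-1-olate (C8–C8a aryne) | [Li]OC[C@@H](CC1=CC=C(OCOC)C#C1)c1cc(OC)c(OC)c(OC)c1OC | intermediate
16 | [(S)-7-(methoxymethoxy)-3-(2,3,4,5-tetramethoxyphenyl)chroman-8-yl]lithium | COc1cc([C@H]2COc3c(ccc(OCOC)c3[Li])C2)c(OC)c(OC)c1OC | intermediate
17 | lithium trimethoxy[(S)-7-(methoxymethoxy)-3-(2,3,4,5-tetramethoxyphenyl)chroman-8-yl]borate | [Li+].COc1cc([C@H]2COc3c(ccc(OCOC)c3[B-](OC)(OC)OC)C2)c(OC)c(OC)c1OC | intermediate
18 | (S)-7-(methoxymethoxy)-3-(2,3,4,5-tetramethoxyphenyl)chroman-8-ol | COc1cc([C@H]2COc3c(ccc(OCOC)c3O)C2)c(OC)c(OC)c1OC | intermediate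
19 | (S)-8-methoxy-7-(methoxymethoxy)-3-(2,3,4,5-tetramethoxyphenyl)chroman | COc1cc([C@H]2COc3c(ccc(OCOC)c3OC)C2)c(OC)c(OC)c1OC | intermediate
20 | (S)-8-methoxy-3-(2,3,4,5-tetramethoxyphenyl)chroman-7-ol | COc1cc([C@H]2COc3c(ccc(O)c3OC)C2)c(OC)c(OC)c1OC | target

**Step count**
Total: 11 steps. Longest linear sequence: 8 steps (1 → 3 → 4 → 7 → 13 → 14 → 18 → 19 → 20; the branch from 8 through 9, 10 and 11 is equally long).

**Steps most likely to fail**

Step 9 (proposed new method). Intermolecular capture of the aryne by the amide base or by a second alkoxide may compete with ring closure, and the C8 anion may be quenched by proton transfer before the borate is added, giving ring closure without hydroxylation. Fallback with known chemistry, setting out from 14: intramolecular Pd-catalysed C–O coupling of the aryl bromide with the primary alcohol (Pd(OAc)2, 2-(di-tert-butylphosphino)-1,1'-binaphthyl, Cs2CO3, toluene, 80 °C) should give (S)-7-(methoxymethoxy)-3-(2,3,4,5-tetramethoxyphenyl)chroman F1. Directed ortho-lithiation of F1 with n-BuLi/TMEDA in THF (−78 → 0 °C) at C8, the position flanked by O1 and the OMOM group, gives the same aryllithium 16. B(OMe)3 followed by AcOH/H2O2 then leads through 17 back to the route at 18.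

Step 7. The diastereoselectivity may be eroded by epimerisation of the acidic α-aryl imide centre, and the electron-rich benzylic bromide may ionise or self-condense before it is alkylated. Fallback that avoids both the bromide and the enolate, setting out from 4 and 9: Perkin condensation (Ac2O, Et3N, 100 °C, then aqueous hydrolysis) should give (E)-3-[2-bromo-4-(methoxymethoxy)phenyl]-2-(2,3,4,5-tetramethoxyphenyl)prop-2-enoic acid F2. Enantioselective hydrogenation of this α-aryl cinnamic acid (H2, [Ir(cod)(L*)][B(3,5-(CF3)2C6H3)4] with L* a chiral spiro phosphine–oxazoline, Et3N, MeOH; the ligand antipode is chosen to deliver the (S) acid) should give (S)-3-[2-bromo-4-(methoxymethoxy)phenyl]-2-(2,3,4,5-tetramethoxyphenyl)propanoic acid F3. Reduction with BH3·SMe2 in THF returns to the route at 14.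

Step 2. Over-oxidation may occur, either by C–C cleavage through the enolisable arylacetaldehyde or by oxidation of the tetramethoxyarene ring. Fallback that forms the acetic acid side chain at the acid oxidation level, setting out from 1: bromination with NBS in MeCN should give 1-bromo-2,3,4,5-tetramethoxybenzene F4. Pd-catalysed α-arylation of the zinc enolate BrZnCH2CO2t-Bu (Pd(dba)2, P(t-Bu)3, THF, rt) should give tert-butyl 2-(2,3,4,5-tetramethoxyphenyl)acetate F5. CF3CO2H in CH2Cl2 cleaves the ester and the route is rejoined at 4.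

**Further compounds**
F1 | step 9 | (S)-7-(methoxymethoxy)-3-(2,3,4,5-tetramethoxyphenyl)chroman | COc1cc([C@H]2COc3cc(OCOC)ccc3C2)c(OC)c(OC)c1OC
F2 | step 7 | (E)-3-[2-bromo-4-(methoxymethoxy)phenyl]-2-(2,3,4,5-tetramethoxyphenyl)prop-2-enoic acid | OC(=O)/C(=C/c1ccc(OCOC)cc1Br)c1cc(OC)c(OC)c(OC)c1OC
F3 | step 7 | (S)-3-[2-bromo-4-(methoxymethoxy)phenyl]-2-(2,3,4,5-tetramethoxyphenyl)propanoic acid | OC(=O)[C@@H](Cc1ccc(OCOC)cc1Br)c1cc(OC)c(OC)c(OC)c1OC
F4 | step 2 | 1-bromo-2,3,4,5-tetramethoxybenzene | COc1cc(Br)c(OC)c(OC)c1OC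
F5 | step 2 | tert-butyl 2-(2,3,4,5-tetramethoxyphenyl)acetate | COc1cc(CC(=O)OC(C)(C)C)c(OC)c(OC)c1OC
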